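**Plan**

- Retrosynthesis: the C7 aldehyde comes from a hydroxymethyl group and the C6 phenol from an aryl–silicon bond. Ring A is then cut at C3a–C7a, C4–C5 and C6–C7 into three alkynes.
- Enabling feature: ring A (C3a, C4, C5, C6, C7, C7a) is fused to ring B at C3a/C7a and carries an ortho oxygen/one-carbon pair at C6/C7. The alkynes C3a≡C4, C7a≡C7 and C5≡C6 can therefore be joined pairwise by two three-atom tethers, C3–C2–C1 and CH2–O–Si, with silicon standing in for the C6 oxygen.
- Further cuts: the Si–O bond, the C2=CMe2 bond (β-lactone, loss of CO2), C2–C3 (propargylation), C1–alkyne (conjugate alkynylation of an arylidene Meldrum's acid) and the two C–O bonds of the benzodioxane.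
- Forward order: the benzodioxane ring is made first, the acyclic triyne is then built on its aldehyde carbon, rings A and B and a temporary oxasilole close together in one step, and two oxidations finish the synthesis.
- Stereochemistry: the benzodioxane centre (S) comes from Sharpless epoxidation of prenol, with inversion when the epoxide is opened. C1 (S) comes from ligand-controlled copper-catalysed alkynylation; no later step touches either centre.

Key step: step 15

Abbreviations: Ar = (3S)-3-(2-hydroxypropan-2-yl)-7-methyl-2,3-dihydro-1,4-benzodioxin-5-yl; TBS = tert-butyldimethylsilyl. Atom labels C1–C7a are those of the indane core of the target.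

Assumption: the sense of induction of the copper/P,N-ligand catalyst in step 6 is not predicted here. The ligand antipode that gives the (S) propargylic centre is to be identified in the first run; both antipodes are accessible.

**Route**

Step 1
Reactants: 1 creosol (2-methoxy-4-methylphenol)
Product: 2 2-hydroxy-3-methoxy-5-methylbenzaldehyde
Conditions: MgCl2, Et3N, (CH2O)n, MeCN, reflux; aq. HCl work-up
Reagents that add atoms: paraformaldehyde (as formaldehyde), C=O
Why: Casnati–Skattebøl ortho-formylation, in which the magnesium phenoxide delivers formaldehyde to the only free position ortho to the hydroxyl group, the other ortho carbon carrying the methoxy group.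

Step 2
Reactants: 2 2-hydroxy-3-methoxy-5-methylbenzaldehyde
Product: 3 2,3-dihydroxy-5-methylbenzaldehyde
Conditions: BBr3, CH2Cl2, −78 to 0 °C; H2O
Reagents that add atoms: none
Why: Lewis acid-mediated aryl methyl ether cleavage should free the second phenol while the aldehyde is left alone at low temperature.

Step 3
Reactants: 4 prenol (3-methylbut-2-en-1-ol)
Product: 6 [(2R)-3,3-dimethyloxiran-2-yl]methyl 4-methylbenzenesulfonate, via epoxy alcohol 5 (not isolated)
Conditions: Ti(OiPr)4 (5 mol %), D-(−)-diisopropyl tartrate (7 mol %), t-BuOOH, 4 Å MS, CH2Cl2, −20 °C; P(OMe)3; then TsCl, Et3N, DMAP (cat.), −10 °C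
Reagents that add atoms: tert-butyl hydroperoxide, CC(C)(C)OO; p-toluenesulfonyl chloride, Cc1ccc(cc1)S(=O)(=O)Cl
Why: Katsuki–Sharpless asymmetric epoxidation of a primary allylic alcohol, in which the D-(−)-tartrate (antipode of the natural ester that gives the 2S series) directs oxygen to the face that gives the (2R) epoxide, and sulfonylation in the same flask avoids isolating the small water-soluble epoxy alcohol.

Step 4
Reactants: 3 2,3-dihydroxy-5-methylbenzaldehyde; 6 [(2R)-3,3-dimethyloxiran-2-yl]methyl 4-methylbenzenesulfonate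
Product: 8 (3S)-3-(2-hydroxypropan-2-yl)-7-methyl-2,3-dihydro-1,4-benzodioxine-5-carbaldehyde, via glycidyl ether phenoxide 7 (not isolated)
Conditions: NaH (2.1 equiv), DMSO, 20 °C; add 6, 20 to 60 °C; H2O
Reagents that add atoms: none
Why: Williamson etherification followed by intramolecular epoxide opening, in which the 3-oxide of the dianion (not conjugated to the formyl group) displaces the primary tosylate and the remaining 2-phenoxide then opens the epoxide 6-exo-tet at the secondary carbon with inversion, turning the (R) epoxide carbon into the (S) benzodioxane centre.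

Step 5
Reactants: 8 (3S)-3-(2-hydroxypropan-2-yl)-7-methyl-2,3-dihydro-1,4-benzodioxine-5-carbaldehyde; 9 Meldrum's acid
Product: 10 5-(Ar-methylidene)-2,2-dimethyl-1,3-dioxane-4,6-dione
Conditions: pyrrolidinium acetate (10 mol %), toluene, 25 °C
Reagents that add atoms: none
Why: Knoevenagel condensation of an aromatic aldehyde with a highly acidic methylene compound should proceed under mild amine-salt catalysis, and no free ortho phenol is present to divert the product to a coumarin.

Step 6
Reactants: 10 5-(Ar-methylidene)-2,2-dimethyl-1,3-dioxane-4,6-dione; 11 tert-butyldimethyl(prop-2-yn-1-yloxy)silane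
Product: 12 5-[(1S)-1-Ar-4-(TBS-oxy)but-2-yn-1-yl]-2,2-dimethyl-1,3-dioxane-4,6-dione
Conditions: Cu(OAc)2·H2O (5 mol %), sodium L-ascorbate (10 mol %), atropisomeric P,N ligand of the StackPhos type (6 mol %, one antipode), H2O/t-BuOH, 0 °C
Reagents that add atoms: none
Why: copper-catalysed enantioselective conjugate alkynylation of an arylidene Meldrum's acid, in which ascorbate reduces the divalent copper salt to monovalent copper and the ligated acetylide adds to one face of the doubly activated alkene, so that the catalyst and not the distant benzodioxane centre sets C1 as (S).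

Step 7
Reactants: 12 5-[(1S)-1-Ar-4-(TBS-oxy)but-2-yn-1-yl]-2,2-dimethyl-1,3-dioxane-4,6-dione
Product: 13 5-[(1S)-1-Ar-4-(TBS-oxy)but-2-yn-1-yl]-2,2-dimethyl-5-(prop-2-yn-1-yl)-1,3-dioxane-4,6-dione
Conditions: propargyl bromide, K2CO3, DMF, 0 to 25 °C
Reagents that add atoms: propargyl bromide, C#CCBr
Why: malonate-type C-alkylation of the acidic monosubstituted Meldrum's acid with an unhindered SN2 electrophile, under a carbonate base too weak to affect the tertiary alcohol, the silyl ether or the C1–H.

Step 8
Reactants: 13 5-[(1S)-1-Ar-4-(TBS-oxy)but-2-yn-1-yl]-2,2-dimethyl-5-(prop-2-yn-1-yl)-1,3-dioxane-4,6-dione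
Product: 14 2-[(1S)-1-Ar-4-(TBS-oxy)but-2-yn-1-yl]-2-(methoxycarbonyl)pent-4-ynoic acid (both epimers at C2, which converge later)
Conditions: NaOMe, MeOH, 0 to 25 °C; then AcOH
Reagents that add atoms: sodium methoxide, C[O-].[Na+]
Why: alkoxide ring opening of a 5,5-disubstituted Meldrum's acid (acyl substitution with loss of acetone) should stop at the malonic half-ester, because the carboxylate that forms is inert to methoxide.

Step 9
Reactants: 14 2-[(1S)-1-Ar-4-(TBS-oxy)but-2-yn-1-yl]-2-(methoxycarbonyl)pent-4-ynoic acid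
Product: 15 2-[(1S)-1-Ar-4-(TBS-oxy)but-2-yn-1-yl]-2-(2-hydroxypropan-2-yl)pent-4-ynoic acid (both epimers at C2)
Conditions: MeMgBr (8 equiv), anhydrous CeCl3, THF, −78 to 0 °C; cold 0.5 M HCl
Reagents that add atoms: methylmagnesium bromide, C[Mg]Br
Why: double Grignard addition to an ester, in which the small, weakly basic cerium-modified methyl nucleophile adds twice to the ester and leaves the magnesium carboxylate untouched, giving the tertiary β-hydroxy acid.

Step 10
Reactants: 15 2-[(1S)-1-Ar-4-(TBS-oxy)but-2-yn-1-yl]-2-(2-hydroxypropan-2-yl)pent-4-ynoic acid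
Product: 16 3-[(1S)-1-Ar-4-(TBS-oxy)but-2-yn-1-yl]-4,4-dimethyl-3-(prop-2-yn-1-yl)oxetan-2-one (both epimers at C3)
Conditions: PhSO2Cl, pyridine, 0 to 5 °C
Reagents that add atoms: none
Why: Adam β-lactonisation, in which the carboxyl group is activated as a mixed sulfonic anhydride and the tertiary β-hydroxyl closes the four-membered ring by acyl substitution, tertiary alcohols being inert to the sulfonyl chloride itself.

Step 11
Reactants: 16 3-[(1S)-1-Ar-4-(TBS-oxy)but-2-yn-1-yl]-4,4-dimethyl-3-(prop-2-yn-1-yl)oxetan-2-one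
Product: 17 tert-butyldimethylsilyl ether of (4R)-4-Ar-5-(propan-2-ylidene)octa-2,7-diyn-1-ol
Conditions: degassed o-xylene, 140 °C
Reagents that add atoms: none
Why: thermal [2+2] cycloreversion of the β-lactone (decarboxylation) places the double bond regiospecifically between C2 and the dimethyl carbon under neutral conditions, a placement that acid-mediated dehydration would not guarantee.

Step 12
Reactants: 17 tert-butyldimethylsilyl ether of (4R)-4-Ar-5-(propan-2-ylidene)octa-2,7-diyn-1-ol
Product: 18 (4R)-4-Ar-5-(propan-2-ylidene)octa-2,7-diyn-1-ol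
Conditions: HF·pyridine, pyridine, THF, 0 to 25 °C
Reagents that add atoms: none
Why: fluoride cleavage of a primary silyl ether under buffered, non-basic conditions should spare the C1–H, which is now benzylic, propargylic and allylic.

Step 13
Reactants: 19 chlorodiisopropylsilane; 20 ethynylmagnesium bromide
Product: 21 ethynyldiisopropylsilane
Conditions: THF, 0 to 25 °C; distillation
Reagents that add atoms: none
Why: nucleophilic substitution at silicon by an alkynyl Grignard reagent displaces chloride and keeps the Si–H bond as a latent leaving group.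

Step 14
Reactants: 21 ethynyldiisopropylsilane; 18 (4R)-4-Ar-5-(propan-2-ylidene)octa-2,7-diyn-1-ol
Product: 23 ethynyl(diisopropyl)silyl ether of (4R)-4-Ar-5-(propan-2-ylidene)octa-2,7-diyn-1-ol, via bromosilane 22 (not isolated)
Conditions: N-bromosuccinimide, CH2Cl2, 0 °C; then 18, Et3N, DMAP (cat.), CH2Cl2, 0 °C
Reagents that add atoms: none
Why: Si–H bromination followed by amine-promoted silyl ether formation, in which the primary propargylic alcohol reacts and the hindered tertiary alcohol should not at 0 °C with one equivalent of the diisopropylsilyl bromide.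

Step 15
Reactants: 23 ethynyl(diisopropyl)silyl ether of (4R)-4-Ar-5-(propan-2-ylidene)octa-2,7-diyn-1-ol
Product: 24 (1S)-1-Ar-2-(propan-2-ylidene)indane whose C6–C7 bond is fused to a 1,1-diisopropyl-1,3-dihydro-2,1-oxasilole (Si on C6, CH2 on C7)
Conditions: RhCl(PPh3)3 (5 mol %), degassed toluene (0.01 M), 80 °C
Reagents that add atoms: none
Why: Monovalent rhodium couples the terminal alkyne C3a≡C4 oxidatively with the internal alkyne C7a≡C7 to give a rhodacyclopentadiene of trivalent rhodium, the silyl alkyne C5≡C6 inserts, and reductive elimination releases the benzene and returns the catalyst; the closest known reactions are RhCl(PPh3)3-catalysed cyclotrimerisations of tethered triynes, including alkynylsilyl ethers of propargylic alcohols. Ring B closes as a five-membered carbocycle when C3a–C7a forms across the C3–C2–C1 tether, the oxasilole closes as a five-membered ring when C6–C7 forms across the CH2–O–Si tether, and ring A is completed by the C4–C5 bond. No stereocentre is created, and C1 and the benzodioxane centre are spectators. The step needs regiocontrol, which the two three-atom tethers around the central internal alkyne fix completely, and it needs the intramolecular path to outrun alkyne oligomerisation, which high dilution secures. The neutral, base-free medium should leave the C1–H in place, so no allene forms, and the (R) descriptor of 23 becomes (S) in 24 only through a change of substituent priorities.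

Step 16
Reactants: 24 benzoxasilole-fused (1S)-1-Ar-2-(propan-2-ylidene)indane
Product: 25 (1S)-1-Ar-7-(hydroxymethyl)-2-(propan-2-ylidene)indan-6-ol
Conditions: KF, KHCO3, 30% aq. H2O2, THF/MeOH (1:1), 50 °C
Reagents that add atoms: hydrogen peroxide, OO
Why: Tamao–Fleming oxidation, in which peroxide adds to the alkoxy-activated, fluoride-coordinated silicon, the aryl group migrates from silicon to oxygen at the same ring carbon, and hydrolysis of the Si–O bonds releases the C6 phenol and the C7 hydroxymethyl group while no aldehyde is yet present to undergo Dakin oxidation.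

Step 17
Reactants: 25 (1S)-1-Ar-7-(hydroxymethyl)-2-(propan-2-ylidene)indan-6-ol
Product: 26 Diaporindene H, (1S)-1-Ar-6-hydroxy-2-(propan-2-ylidene)indane-7-carbaldehyde
Conditions: activated MnO2 (excess), CH2Cl2, 25 °C
Reagents that add atoms: none
Why: MnO2 oxidation of a benzylic alcohol should stop at the salicylaldehyde and leave the tertiary alcohol, the phenol, the tetrasubstituted alkene and the C1–H untouched.

**Compound list**

1 | creosol (2-methoxy-4-methylphenol) | Cc1ccc(O)c(OC)c1 | starting material
2 | 2-hydroxy-3-methoxy-5-methylbenzaldehyde | Cc1cc(C=O)c(O)c(OC)c1 | intermediate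
3 | 2,3-dihydroxy-5-methylbenzaldehyde | Cc1cc(C=O)c(O)c(O)c1 | intermediate
4 | prenol (3-methylbut-2-en-1-ol) | CC(C)=CCO | starting material
5 | [(2R)-3,3-dimethyloxiran-2-yl]methanol (not isolated) | OC[C@H]1OC1(C)C | intermediate
6 | [(2R)-3,3-dimethyloxiran-2-yl]methyl 4-methylbenzenesulfonate | Cc1ccc(cc1)S(=O)(=O)OC[C@H]1OC1(C)C | intermediate
7 | 3-{[(2R)-3,3-dimethyloxiran-2-yl]methoxy}-2-hydroxy-5-methylbenzaldehyde (present as its sodium phenoxide, not isolated) | Cc1cc(C=O)c(O)c(OC[C@H]2OC2(C)C)c1 | intermediate
8 | (3S)-3-(2-hydroxypropan-2-yl)-7-methyl-2,3-dihydro-1,4-benzodioxine-5-carbaldehyde | O=Cc1cc(C)cc2c1O[C@H](C(C)(C)O)CO2 | intermediate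
9 | Meldrum's acid (2,2-dimethyl-1,3-dioxane-4,6-dione) | CC1(C)OC(=O)CC(=O)O1 | starting material
10 | 5-(Ar-methylidene)-2,2-dimethyl-1,3-dioxane-4,6-dione | CC1(C)OC(=O)C(=Cc2cc(C)cc3c2O[C@H](C(C)(C)O)CO3)C(=O)O1 | intermediate
11 | tert-butyldimethyl(prop-2-yn-1-yloxy)silane | C#CCO[Si](C)(C)C(C)(C)C | starting material
12 | 5-[(1S)-1-Ar-4-(TBS-oxy)but-2-yn-1-yl]-2,2-dimethyl-1,3-dioxane-4,6-dione | CC1(C)OC(=O)C(C(=O)O1)[C@@H](C#CCO[Si](C)(C)C(C)(C)C)c1cc(C)cc2c1O[C@H](C(C)(C)O)CO2 | intermediate
13 | 5-[(1S)-1-Ar-4-(TBS-oxy)but-2-yn-1-yl]-2,2-dimethyl-5-(prop-2-yn-1-yl)-1,3-dioxane-4,6-dione | CC1(C)OC(=O)C(CC#C)(C(=O)O1)[C@@H](C#CCO[Si](C)(C)C(C)(C)C)c1cc(C)cc2c1O[C@H](C(C)(C)O)CO2 | intermediate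
14 | 2-[(1S)-1-Ar-4-(TBS-oxy)but-2-yn-1-yl]-2-(methoxycarbonyl)pent-4-ynoic acid (both epimers at C2) | COC(=O)C(CC#C)(C(=O)O)[C@@H](C#CCO[Si](C)(C)C(C)(C)C)c1cc(C)cc2c1O[C@H](C(C)(C)O)CO2 | intermediate
15 | 2-[(1S)-1-Ar-4-(TBS-oxy)but-2-yn-1-yl]-2-(2-hydroxypropan-2-yl)pent-4-ynoic acid (both epimers at C2) | CC(C)(O)C(CC#C)(C(=O)O)[C@@H](C#CCO[Si](C)(C)C(C)(C)C)c1cc(C)cc2c1O[C@H](C(C)(C)O)CO2 | intermediate
16 | 3-[(1S)-1-Ar-4-(TBS-oxy)but-2-yn-1-yl]-4,4-dimethyl-3-(prop-2-yn-1-yl)oxetan-2-one (both epimers at C3) | CC1(C)OC(=O)C1(CC#C)[C@@H](C#CCO[Si](C)(C)C(C)(C)C)c1cc(C)cc2c1O[C@H](C(C)(C)O)CO2 | intermediate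
17 | tert-butyldimethylsilyl ether of (4R)-4-Ar-5-(propan-2-ylidene)octa-2,7-diyn-1-ol | CC(C)=C(CC#C)[C@@H](C#CCO[Si](C)(C)C(C)(C)C)c1cc(C)cc2c1O[C@H](C(C)(C)O)CO2 | intermediate
18 | (4R)-4-Ar-5-(propan-2-ylidene)octa-2,7-diyn-1-ol | CC(C)=C(CC#C)[C@@H](C#CCO)c1cc(C)cc2c1O[C@H](C(C)(C)O)CO2 | intermediate
19 | chlorodiisopropylsilane | CC(C)[SiH](Cl)C(C)C | starting material
20 | ethynylmagnesium bromide | C#C[Mg]Br | starting material
21 | ethynyldiisopropylsilane | C#C[SiH](C(C)C)C(C)C | intermediate
22 | bromo(ethynyl)diisopropylsilane (not isolated) | C#C[Si](Br)(C(C)C)C(C)C | intermediate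
23 | ethynyl(diisopropyl)silyl ether of (4R)-4-Ar-5-(propan-2-ylidene)octa-2,7-diyn-1-ol | C#C[Si](C(C)C)(C(C)C)OCC#C[C@H](C(=C(C)C)CC#C)c1cc(C)cc2c1O[C@H](C(C)(C)O)CO2 | intermediate
24 | (1S)-1-Ar-2-(propan-2-ylidene)indane fused at C6–C7 to a 1,1-diisopropyl-1,3-dihydro-2,1-oxasilole (Si on C6, CH2 on C7) | CC(C)=C1Cc2ccc3[Si](C(C)C)(C(C)C)OCc3c2[C@H]1c1cc(C)cc2c1O[C@H](C(C)(C)O)CO2 | intermediate
25 | (1S)-1-Ar-7-(hydroxymethyl)-2-(propan-2-ylidene)indan-6-ol | CC(C)=C1Cc2ccc(O)c(CO)c2[C@H]1c1cc(C)cc2c1O[C@H](C(C)(C)O)CO2 | intermediate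
26 | Diaporindene H | CC(C)=C1Cc2ccc(O)c(C=O)c2[C@H]1c1cc(C)cc2c1O[C@H](C(C)(C)O)CO2 | target

**Step count and risks**

Total step count: 17. Longest linear sequence: 15 steps (1, 2, 4–12, 14–17, from creosol).

Three steps most likely to fail:

Step 9. The ester sits on a fully substituted carbon next to a magnesium carboxylate, so the second methyl addition may stall, or the intermediate methyl ketone may be enolised and lose CO2 on work-up. The fallback forms the bond to the dimethyl carbinol by an aldol reaction instead. It sets out from 13, which is heated in wet pyridine (100 °C) to hydrolyse the dioxanedione and lose one carboxyl group, giving 2-[(1S)-1-Ar-4-(TBS-oxy)but-2-yn-1-yl]pent-4-ynoic acid F1 (both epimers at C2). Lithium diisopropylamide (3.3 equiv, THF, −78 to 0 °C) then forms the acetylide and the carboxylic acid enediolate, and addition of acetone at −78 °C should give the β-hydroxy acid by the carboxylic acid dianion aldol. The fallback comes back to the route at 15.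

Step 16. The diisopropyl-substituted aryl–silicon bond is hindered, so peroxide attack may be slow and fluoride-induced protodesilylation at C6 may compete with aryl migration. The fallback replaces silicon by boron as the tether atom. It sets out from 18, which is mixed with diisopropyl ethynylboronate in 1,2-dichloroethane so that ester exchange gives the ethynyl(isopropoxy)boryl ether of 18 F5 in the flask. Cp*RuCl(cod) (5 mol %, 25 °C) then cyclotrimerises this boron-tethered triyne, forming the same three bonds, and aqueous work-up gives the (1S)-1-Ar-2-(propan-2-ylidene)indane fused at C6–C7 to a 1-hydroxy-1,3-dihydro-2,1-benzoxaborole F6. Oxidation of the aryl–boron bond with H2O2/NaOH in THF at 0 °C gives the phenol and the hydroxymethyl group. The fallback comes back to the route at 25.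

Step 15. The C1–H of 23 is benzylic, propargylic and allylic and may migrate to an allene on the metal, and the hindered insertion of the silyl alkyne next to the aryl-bearing carbon may be outrun by intermolecular alkyne oligomerisation. The fallback changes the order of events and closes the rings while C2 is still quaternary, which removes the allylic activation and adds a gem-disubstituent effect. It sets out from 16, which is desilylated with HF·pyridine to 3-[(1S)-1-Ar-4-hydroxybut-2-yn-1-yl]-4,4-dimethyl-3-(prop-2-yn-1-yl)oxetan-2-one F2. This is silylated with bromosilane 22 (made from 21 and N-bromosuccinimide; Et3N, DMAP) to give the ethynyl(diisopropyl)silyl ether of the lactone alcohol F3. Cyclotrimerisation with RhCl(PPh3)3 in toluene at 80 °C gives the benzoxasilole-fused indane with the β-lactone spiro-linked at C2 F4, and heating in o-xylene at 140 °C expels CO2 to form the isopropylidene group. The fallback comes back to the route at 24.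

Further compounds
F1 | step 9 | 2-[(1S)-1-Ar-4-(TBS-oxy)but-2-yn-1-yl]pent-4-ynoic acid (both epimers at C2) | C#CCC(C(=O)O)[C@@H](C#CCO[Si](C)(C)C(C)(C)C)c1cc(C)cc2c1O[C@H](C(C)(C)O)CO2
F2 | step 15 | 3-[(1S)-1-Ar-4-hydroxybut-2-yn-1-yl]-4,4-dimethyl-3-(prop-2-yn-1-yl)oxetan-2-one (both epimers at C3) | CC1(C)OC(=O)C1(CC#C)[C@@H](C#CCO)c1cc(C)cc2c1O[C@H](C(C)(C)O)CO2
F3 | step 15 | ethynyl(diisopropyl)silyl ether of F2 | CC1(C)OC(=O)C1(CC#C)[C@@H](C#CCO[Si](C#C)(C(C)C)C(C)C)c1cc(C)cc2c1O[C@H](C(C)(C)O)CO2
F4 | step 15 | (1S)-1-Ar-indane fused at C6–C7 to the 1,1-diisopropyl-1,3-dihydro-2,1-oxasilole and spiro-linked at C2 to a 4,4-dimethyloxetan-2-one (both epimers at C2) | CC1(C)OC(=O)C12Cc3ccc4[Si](C(C)C)(C(C)C)OCc4c3[C@H]2c1cc(C)cc2c1O[C@H](C(C)(C)O)CO2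
F5 | step 16 | ethynyl(isopropoxy)boryl ether of 18 (not isolated) | CC(C)=C(CC#C)[C@@H](C#CCOB(C#C)OC(C)C)c1cc(C)cc2c1O[C@H](C(C)(C)O)CO2
F6 | step 16 | (1S)-1-Ar-2-(propan-2-ylidene)indane fused at C6–C7 to a 1-hydroxy-1,3-dihydro-2,1-benzoxaborole (B on C6, CH2 on C7) | CC(C)=C1Cc2ccc3B(O)OCc3c2[C@H]1c1cc(C)cc2c1O[C@H](C(C)(C)O)CO2
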